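Measured against a run of 1.5 h, the half-life of reaction-phase target by decomposition alone is shorter, 0.10 h, so the yield turns on what reaches the second phase first.

    reagent in the reaction phase ⇌ reagent in the second phase, rate k1*([reagent in the reaction phase] - [reagent in the second phase]/K1) per volume of the first phase (K1 = 0.39, k1 = 0.00182 /s)
    starting material + reagent in the reaction phase → target (k2 = 0.0105 /M/s)
    target ⇌ product in the second phase, rate k3*([target] - [product in the second phase]/K3) per volume of the first phase (K3 = 30.4, k3 = 0.00106 /s)
    target → decomposed product (k4 = 0.00193 /s)
    reagent in the reaction phase + target → over-reaction product (k5 = 0.0386 /M/s)

starting material 0.17 M; reagent in the second phase 1.20 equiv; time 1.5 h; volume of the second phase over the first 1.0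

- amount of target and product in the second phase together at 1.5 h, in percent of the starting material charged
- part of the starting material charged that has reacted at 1.5 h

- amounts and yields of target count product in the second phase too
- in the second phase: reagent in the second phase, product in the second phase; everything else is in the first
- charges count per volume of the first phase; a concentration in a rate is the amount of a species over the volume of its own phase; every rate counts per litre of the first phase
- run time (flask): 1.5 h

- Turned round, the question is what the given numbers would need for a share of reacted material above 0.5 to reach the second phase. The rule is the escape share (a selectivity for the second phase): the transfer coefficient of target over the sum of that coefficient, the decomposition constant, and the over-reaction constant times c(reagent in the reaction phase). Back-transfer is neglected at a partition ratio of 30.4.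
- With c(reagent in the reaction phase) at zero, the share is highest, and this escape ceiling is 0.355. A share above 0.5 needs a transfer coefficient above the decomposition constant, but here it is lower, by a factor of 1.82.
- The other end of the band comes from the whole reagent charge at phase equilibrium, which puts 0.147 M in the reaction phase. Over-reaction then outruns decomposition, and the share falls to 0.122. Control of the target's loss changes hands at c(reagent in the reaction phase) = 0.0500 M.
- This reckoning commits to a yield between 0.122 and 0.355 of the material reacted, and it stops there, without a conversion of its own.
- The forecast goes further, with 17% for the yield, on the ground that “only the part that escapes there survives”, and 80% for the conversion, on the separate ground that over-reaction consumes the reagent.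
- The flask gives 16.4% at a conversion of 81.1%, a share of 0.202, under the ceiling and above the lower end. At 1.50 h this flask holds 32.6% decomposed product and 32.1% over-reaction product. The neighbour flask with 0.068 M of starting material, at the same equivalents and time, has the same two constants and so the same ceiling. At its conversion of 73.9% the ceiling allows 26.2%, and that neighbour flask gives 18.3%.

Its constants come from no measurement; no experiment stands behind them.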